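## Overview

- Retrosynthesis: the sulfate S–O bond at O3 and the benzyl ether at O4' are removed first, the C3–O bond is traced back to oxidation of the C2=C3 bond of a flavone, and ring C is then cut at C4–C4a (acyl–arene bond) and at O1–C2 (aryl vinyl ether bond).
- This leaves two bought benzene rings: 3,5-dimethoxyphenol (ring A) and vanillin (ring B), the latter homologated to an arylpropiolate that supplies C2, C3 and C4.
- Forward: the two pieces are joined at O1–C2 by conjugate addition of the phenol to the ynoate. Ring C is closed last, at C4–C4a, by intramolecular Friedel–Crafts acylation of the derived β-aryloxyacrylic acid. C3 hydroxylation, unmasking of 5-OH, 3-O-sulfation and debenzylation follow.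
- Enabling feature: ring A (C4a, C5, C6, C7, C8, C8a) carries oxygen at C5, C7 and C8a. Before closure it is therefore a symmetric 3,5-dimethoxyphenyl ether with two equivalent ortho carbons, each activated by all three oxygens; whichever one attacks the C4 acyl carbon becomes C4a and the same flavone results.
- Stereochemistry: the target has no stereocentre. The enol ether geometry of the acrylate and the racemic 2,3-epoxide are transient and vanish when ring C becomes aromatic.

Key step: step 6

Remark: the target is taken as the free hydrogen sulfate as drawn; because an aryl hydrogen sulfate is cleaved by its own acidity, the sulfate is carried as its triethylammonium salt and the free acid is liberated only in the last step, cold.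

## Route

Step 1
Reactants: 1 vanillin
Product: 2 4-(benzyloxy)-3-methoxybenzaldehyde (O-benzylvanillin)
Conditions: BnBr, K2CO3, DMF, rt
Reagents that add atoms: benzyl bromide, BrCc1ccccc1
Why: Williamson ether synthesis, in which the phenoxide is alkylated by the benzylic bromide while the aldehyde is untouched.

Step 2
Reactants: 2 4-(benzyloxy)-3-methoxybenzaldehyde
Product: 3 1-(benzyloxy)-4-(2,2-dibromovinyl)-2-methoxybenzene
Conditions: CBr4, PPh3, Zn dust, CH2Cl2, 0 °C to rt
Reagents that add atoms: carbon tetrabromide, BrC(Br)(Br)Br
Why: First stage of the Corey–Fuchs sequence, a Wittig olefination of the aromatic aldehyde by Ph3P=CBr2 generated in the flask.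

Step 3
Reactants: 3 1-(benzyloxy)-4-(2,2-dibromovinyl)-2-methoxybenzene
Product: 5 ethyl 3-(4-benzyloxy-3-methoxyphenyl)propiolate, via lithium arylacetylide 4 (not isolated)
Conditions: n-BuLi (2.1 equiv), THF, −78 °C; then ClCO2Et, −78 °C to rt
Reagents that add atoms: ethyl chloroformate, CCOC(=O)Cl; n-butyllithium, [Li]CCCC (supplies only the lithium of intermediate 4)
Why: Second stage of the Corey–Fuchs sequence, in which bromine–lithium exchange, Fritsch–Buttenberg–Wiechell rearrangement and deprotonation give the lithium acetylide, which is C-acylated by the chloroformate.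

Step 4
Reactants: 5 ethyl 3-(4-benzyloxy-3-methoxyphenyl)propiolate; 6 3,5-dimethoxyphenol
Product: 7 ethyl (Z)-3-(4-benzyloxy-3-methoxyphenyl)-3-(3,5-dimethoxyphenoxy)acrylate
Conditions: K2CO3 (0.5 equiv), DMF, 80 °C
Reagents that add atoms: none
Why: Base-mediated oxa-Michael addition, in which the phenoxide oxygen adds to the β-carbon of the ynoate (forming O1–C2) and anti protonation of the allenolate should give mainly the Z enol ether; an E/Z mixture would still be usable because step 6 tolerates either geometry.

Step 5
Reactants: 7 ethyl (Z)-3-(4-benzyloxy-3-methoxyphenyl)-3-(3,5-dimethoxyphenoxy)acrylate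
Product: 8 (Z)-3-(4-benzyloxy-3-methoxyphenyl)-3-(3,5-dimethoxyphenoxy)acrylic acid
Conditions: LiOH·H2O, THF/MeOH/H2O, rt; then 1 M HCl to pH 3, 0 °C
Reagents that add atoms: lithium hydroxide, [Li+].[OH-]
Why: Ester saponification by acyl–oxygen cleavage at room temperature, followed by a cold acidification that is too mild to hydrolyse the conjugated aryl enol ether.

Step 6
Reactants: 8 (Z)-3-(4-benzyloxy-3-methoxyphenyl)-3-(3,5-dimethoxyphenoxy)acrylic acid
Product: 10 4'-benzyloxy-5,7,3'-trimethoxyflavone, via mixed trifluoroacetic anhydride 9 (not isolated)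
Conditions: TFAA (1.5 equiv), CH2Cl2, 0 °C to rt; aq. NaHCO3 work-up
Reagents that add atoms: trifluoroacetic anhydride, O=C(OC(=O)C(F)(F)F)C(F)(F)F (its trifluoroacetyl group is held only by intermediate 9; nothing of it remains in 10)
Why: TFAA converts the acid into the mixed anhydride 9, whose acyl carbon (the future C4), ionising toward an acylium ion conjugated with the enol ether, is attacked by an ortho carbon of the 3,5-dimethoxyphenoxy ring, and loss of the ring proton together with trifluoroacetate gives the aromatic pyran-4-one. The closest known reaction type is the Ruhemann flavone synthesis, the intramolecular Friedel–Crafts acylation of a β-aryloxycinnamic acid, run here with anhydride activation in place of mineral acid or AlCl3. Ring C closes by C4–C4a bond formation in a 6-exo-trig attack on the acyl carbon, with the C2=C3 bond lying inside the new six-membered ring; no stereocentre is formed and the alkene geometry disappears on aromatisation. The step needs regioselectivity on ring A and chemoselectivity against ring B: the first is secured by the symmetry of the ether, whose two ortho carbons are equivalent and each ortho to the ether oxygen, ortho to one methoxy and para to the other, while the para carbon cannot reach the tether; the second by the Z geometry, which holds the acyl group next to ring A, and by the much higher nucleophilicity of the phloroglucinol-type ring. Should some E isomer be present, the push–pull enol ether can rotate about C2–C3 in the activated acyl species, so both isomers should funnel into the same closure. Mild anhydride activation at or below room temperature spares the benzyl ether and avoids strong protic acid, which could reverse the oxa-Michael addition and lead to a 4-arylcoumarin.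

Step 7
Reactants: 10 4'-benzyloxy-5,7,3'-trimethoxyflavone
Product: 12 4'-benzyloxy-3-hydroxy-5,7,3'-trimethoxyflavone, via racemic 2,3-epoxyflavanone 11 (not isolated)
Conditions: DMDO (ca. 0.08 M in acetone, 2 equiv), CH2Cl2, 0 °C to rt; evaporate; then p-TsOH·H2O (cat.), CH2Cl2, rt
Reagents that add atoms: dimethyldioxirane, CC1(C)OO1
Why: Dioxirane epoxidation of the C2=C3 bond followed by acid-catalysed epoxide opening at C2 (cation stabilised by O1 and ring B) and loss of the C3 proton, a known route from 5,7-dialkoxyflavones to flavonols that erases both transient stereocentres.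

Step 8
Reactants: 12 4'-benzyloxy-3-hydroxy-5,7,3'-trimethoxyflavone
Product: 13 4'-O-benzylrhamnazin (4'-benzyloxy-3,5-dihydroxy-7,3'-dimethoxyflavone)
Conditions: MgI2·OEt2 (3 equiv), THF/toluene, 70 °C; then 1 M HCl, 0 °C
Reagents that add atoms: none
Why: Chelation-directed ether cleavage, in which magnesium bound between the C4 carbonyl and the peri 5-methoxy oxygen activates only that methyl group for SN2 attack by iodide, while the 7- and 3'-methyl ethers and the benzyl ether, which have no neighbouring carbonyl, should stay.

Step 9
Reactants: 13 4'-O-benzylrhamnazin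
Product: 14 triethylammonium salt of 4'-O-benzylrhamnazin 3-O-sulfate
Conditions: SO3·NEt3 (4 equiv), NEt3, DMF, 60 °C
Reagents that add atoms: sulfur trioxide–triethylamine complex, CC[N+](CC)(CC)S(=O)(=O)[O-]
Why: O-sulfation with a sulfur trioxide–amine complex, which should take the more acidic, weakly hydrogen-bonded 3-hydroxyl and leave the 5-hydroxyl locked in its six-membered chelate with the C4 carbonyl, the product being held as a stable ammonium salt.

Step 10
Reactants: 14 triethylammonium salt of 4'-O-benzylrhamnazin 3-O-sulfate
Product: 15 triethylammonium salt of rhamnazin 3-O-sulfate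
Conditions: H2 (1 atm), 10% Pd/C, MeOH/THF, rt; filter through Celite
Reagents that add atoms: none
Why: Catalytic hydrogenolysis of the aryl benzyl ether, to which the sulfate monoester salt and the flavonol core are inert, run in a neutral medium so that acid-catalysed desulfation cannot start.

Step 11
Reactants: 15 triethylammonium salt of rhamnazin 3-O-sulfate
Product: 16 rhamnazin 3-O-sulfate
Conditions: polystyrenesulfonic acid resin (H+ form), MeOH/H2O, 0 °C; freeze-dry at once
Reagents that add atoms: none
Why: Cation exchange, in which the resin retains triethylammonium and releases the aryl hydrogen sulfate, kept cold and in brief contact so that the labile free acid is not hydrolysed.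

## Compound list

1 | vanillin (4-hydroxy-3-methoxybenzaldehyde) | COc1cc(C=O)ccc1O | starting material
2 | 4-(benzyloxy)-3-methoxybenzaldehyde (O-benzylvanillin) | COc1cc(C=O)ccc1OCc1ccccc1 | intermediate
3 | 1-(benzyloxy)-4-(2,2-dibromovinyl)-2-methoxybenzene | COc1cc(C=C(Br)Br)ccc1OCc1ccccc1 | intermediate
4 | lithium (4-benzyloxy-3-methoxyphenyl)acetylide (formed in the flask, not isolated) | [Li]C#Cc1ccc(OCc2ccccc2)c(OC)c1 | intermediate
5 | ethyl 3-(4-benzyloxy-3-methoxyphenyl)propiolate | CCOC(=O)C#Cc1ccc(OCc2ccccc2)c(OC)c1 | intermediate
6 | 3,5-dimethoxyphenol | COc1cc(O)cc(OC)c1 | starting material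
7 | ethyl (Z)-3-(4-benzyloxy-3-methoxyphenyl)-3-(3,5-dimethoxyphenoxy)acrylate | CCOC(=O)/C=C(\Oc1cc(OC)cc(OC)c1)c1ccc(OCc2ccccc2)c(OC)c1 | intermediate
8 | (Z)-3-(4-benzyloxy-3-methoxyphenyl)-3-(3,5-dimethoxyphenoxy)acrylic acid | OC(=O)/C=C(\Oc1cc(OC)cc(OC)c1)c1ccc(OCc2ccccc2)c(OC)c1 | intermediate
9 | mixed anhydride of acid 8 with trifluoroacetic acid (formed in the flask, not isolated) | O=C(OC(=O)C(F)(F)F)/C=C(\Oc1cc(OC)cc(OC)c1)c1ccc(OCc2ccccc2)c(OC)c1 | intermediate
10 | 4'-benzyloxy-5,7,3'-trimethoxyflavone | COc1cc(OC)c2c(=O)cc(-c3ccc(OCc4ccccc4)c(OC)c3)oc2c1 | intermediate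
11 | 4'-benzyloxy-2,3-epoxy-5,7,3'-trimethoxyflavanone (cis-fused, racemic, one enantiomer drawn; formed in the flask, not isolated) | COc1cc(OC)c2C(=O)[C@@H]3O[C@]3(c4ccc(OCc5ccccc5)c(OC)c4)Oc2c1 | intermediate
12 | 4'-benzyloxy-3-hydroxy-5,7,3'-trimethoxyflavone | COc1cc(OC)c2c(=O)c(O)c(-c3ccc(OCc4ccccc4)c(OC)c3)oc2c1 | intermediate
13 | 4'-O-benzylrhamnazin (4'-benzyloxy-3,5-dihydroxy-7,3'-dimethoxyflavone) | COc1cc(O)c2c(=O)c(O)c(-c3ccc(OCc4ccccc4)c(OC)c3)oc2c1 | intermediate
14 | triethylammonium salt of 4'-O-benzylrhamnazin 3-O-sulfate | COc1cc(O)c2c(=O)c(OS(=O)(=O)[O-])c(-c3ccc(OCc4ccccc4)c(OC)c3)oc2c1.CC[NH+](CC)CC | intermediate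
15 | triethylammonium salt of rhamnazin 3-O-sulfate | COc1cc(O)c2c(=O)c(OS(=O)(=O)[O-])c(-c3ccc(O)c(OC)c3)oc2c1.CC[NH+](CC)CC | intermediate
16 | rhamnazin 3-O-sulfate (5,4'-dihydroxy-7,3'-dimethoxyflavon-3-yl hydrogen sulfate) | COc1cc(O)c2c(=O)c(OS(=O)(=O)O)c(-c3ccc(O)c(OC)c3)oc2c1 | target

## Step count and risks

Total step count: 11. Longest linear sequence: 11 steps, from vanillin 1 to 16; 3,5-dimethoxyphenol 6 enters as bought in step 4.

The three steps most likely to fail, in order of risk:

Step 6, the ring closure. Intermolecular trifluoroacetylation of the electron-rich ring A may outrun the intramolecular acylation, the enol ether may be cleaved by the trifluoroacetic acid that builds up, or E isomer may close onto ring B toward an indenone. The fallback closes ring C at O1–C2 instead. It sets out from aldehyde 2: Claisen–Schmidt condensation with commercial 2'-hydroxy-4',6'-dimethoxyacetophenone (KOH, EtOH, rt) should give the chalcone (E)-3-(4-benzyloxy-3-methoxyphenyl)-1-(2-hydroxy-4,6-dimethoxyphenyl)prop-2-en-1-one F1. Oxidative cyclisation of this 2'-hydroxychalcone with catalytic I2 in DMSO at 120–130 °C (oxa-Michael closure to the flavanone, then iodination and loss of HI, with DMSO regenerating I2) should give flavone 10, where the route is rejoined before step 7.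

Step 8, the selective 5-O-demethylation. Chelation control may be lost: magnesium may be sequestered by the 3-hydroxy-4-keto unit so that the cleavage stalls, and forcing it may cost the benzyl ether or a second methyl ether. The fallback uses global cleavage followed by selective reprotection. It sets out from flavonol 12: BCl3 with pentamethylbenzene as cation scavenger in CH2Cl2 (−78 to 0 °C) should remove both the benzyl ether and the chelated 5-O-methyl group and give rhamnazin (3,5,4'-trihydroxy-7,3'-dimethoxyflavone) F2. One equivalent of benzyl bromide with K2CO3 in DMF at room temperature should then alkylate the 4'-hydroxyl, the most acidic hydroxyl not tied to the C4 carbonyl by a hydrogen bond, and so return to 13 before step 9.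

Step 7, the C3 hydroxylation. The dioxirane may oxidise the electron-rich rings or the benzylic position faster than the electron-poor C2=C3 bond, or the epoxide may open toward ring-contracted or hydrated products instead of the enol. The fallback replaces epoxidation by C3 metalation. It sets out from flavone 10: LDA in THF at −78 °C should remove the C3 proton and give 4'-benzyloxy-3-lithio-5,7,3'-trimethoxyflavone F3. Trimethyl borate should trap it as lithium (4'-benzyloxy-5,7,3'-trimethoxyflavon-3-yl)trimethoxyborate F4, and oxidation in the same flask with H2O2 and acetic acid should turn the C–B bond into the C3–OH of flavonol 12, where the route is rejoined before step 8.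

Further compounds
F1 | step 6 | (E)-3-(4-benzyloxy-3-methoxyphenyl)-1-(2-hydroxy-4,6-dimethoxyphenyl)prop-2-en-1-one | COc1cc(O)c(C(=O)/C=C/c2ccc(OCc3ccccc3)c(OC)c2)c(OC)c1
F2 | step 8 | rhamnazin (3,5,4'-trihydroxy-7,3'-dimethoxyflavone) | COc1cc(O)c2c(=O)c(O)c(-c3ccc(O)c(OC)c3)oc2c1
F3 | step 7 | 4'-benzyloxy-3-lithio-5,7,3'-trimethoxyflavone | COc1cc(OC)c2c(=O)c([Li])c(-c3ccc(OCc4ccccc4)c(OC)c3)oc2c1
F4 | step 7 | lithium (4'-benzyloxy-5,7,3'-trimethoxyflavon-3-yl)trimethoxyborate | [Li+].COc1cc(OC)c2c(=O)c([B-](OC)(OC)OC)c(-c3ccc(OCc4ccccc4)c(OC)c3)oc2c1
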